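**Retrosynthetic overview**
1. Target ⇒ late C6–OH (manganese hydride/O2 hydration of a C6=C7 enol ether from the convex face) and C4 acetonyl (enolate alkylation anti to the C16 chain).
2. Seven-membered ring ⇒ C13–C16 bond by a cathodic cobalt-hydride MHAT 7-endo radical closure of the C13=C14 alkene onto an E,E-dienone that already carries the complete E-enol ester (sets C13 and C16).
3. Dienone ⇒ aldol condensation of a bicyclic methyl ketone with (E)-3-(3-methylbut-2-enoyloxy)acrolein.
4. Pyran ⇒ BF3 closure of a formyl-ketone enol onto the isopropenyl group; C15–C6 bond ⇒ Claisen rearrangement of the β-acylvinyl ether of (1S,4R)-p-mentha-2,8-dien-1-ol (C10 bought, C15 by chirality transfer).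
5. Ring order: cyclohexane (bought) → dihydropyran → cycloheptanone.

Atom labels follow the target SMILES from left to right: C1 (CH3), C2 (C=O), C3 (CH2), C4, C5 (ring C=O), C6 (C–OH), C7 (OCH2), O8, C9 (CMe2), C10, C11, C12, C13 (C–CH3), C14, C15, C16, C17=C18 (enol ester CH=CH), then the 3-methylbut-2-enoyl group.

Assumption: 1 (made industrially from (R)-(+)-limonene for cannabinoid manufacture) is bought as the single (1S,4R) diastereomer, and 6 and 13 are taken as purchasable.

**Step 1**
Reactants: 1 (1S,4R)-p-mentha-2,8-dien-1-ol; 2 but-3-yn-2-one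
Product: 3 (E)-4-{[(1S,4R)-1-methyl-4-(prop-1-en-2-yl)cyclohex-2-en-1-yl]oxy}but-3-en-2-one
Conditions: PMe3 (10 mol %), CH2Cl2, 0 °C to rt
Reagents that add atoms: none
Why: Phosphine-catalysed oxa-Michael (conjugate) addition of the tertiary alcohol to the ynone gives the E β-alkoxy enone under neutral conditions that leave the ionisable tertiary allylic C–O bond and both stereocentres untouched.

**Step 2**
Reactants: 3 (E)-4-{[(1S,4R)-1-methyl-4-(prop-1-en-2-yl)cyclohex-2-en-1-yl]oxy}but-3-en-2-one
Product: 4 2-[(1S,6R)-3-methyl-6-(prop-1-en-2-yl)cyclohex-2-en-1-yl]-3-oxobutanal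
Conditions: o-xylene, 140 °C, sealed tube
Reagents that add atoms: none
Why: The thermal Claisen ([3,3]-sigmatropic) rearrangement is suprafacial on the cyclohexenyl unit, so the new C15–C6 bond forms on the face that carried the C13–O bond, cis to the isopropenyl group at C10 (chirality transfer sets C15).

**Step 3**
Reactants: 4 2-[(1S,6R)-3-methyl-6-(prop-1-en-2-yl)cyclohex-2-en-1-yl]-3-oxobutanal
Product: 5 1-[(4aS,8aR)-1,1,6-trimethyl-4a,7,8,8a-tetrahydro-1H-isochromen-4-yl]ethan-1-one
Conditions: BF3·OEt2 (10 mol %), CH2Cl2, −20 °C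
Reagents that add atoms: none
Why: Lewis-acid-catalysed Markovnikov hydroalkoxylation of the isopropenyl group by the formyl-derived enol oxygen (the cannabidiol-to-tetrahydrocannabinol type of ring closure) gives the six-membered vinylogous ester, cis-fused because C15 and C10 already carry their substituents cis, while low temperature and the more reactive 1,1-disubstituted alkene keep the ring alkene out.

**Step 4**
Reactants: 6 malondialdehyde tetrabutylammonium salt; 7 3-methylbut-2-enoyl chloride
Product: 8 (E)-3-oxoprop-1-en-1-yl 3-methylbut-2-enoate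
Conditions: CH2Cl2, −20 to 0 °C
Reagents that add atoms: none
Why: O-acylation of the delocalised, W-shaped malondialdehyde enolate by the acid chloride gives the E β-acyloxyacrolein, which fixes the enol ester geometry of the target at the outset.

**Step 5**
Reactants: 5 1-[(4aS,8aR)-1,1,6-trimethyl-4a,7,8,8a-tetrahydro-1H-isochromen-4-yl]ethan-1-one; 8 (E)-3-oxoprop-1-en-1-yl 3-methylbut-2-enoate
Product: 11 (1E,3E)-5-oxo-5-[(4aS,8aR)-1,1,6-trimethyl-4a,7,8,8a-tetrahydro-1H-isochromen-4-yl]penta-1,3-dien-1-yl 3-methylbut-2-enoate, via aldol adduct 9 (not isolated), via mesylate 10 (not isolated)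
Conditions: LDA, THF, −78 °C; 8, −78 °C; then MsCl, Et3N, −78 to 0 °C
Reagents that add atoms: none
Why: In this directed aldol condensation the kinetic lithium enolate can form only at the acetyl methyl (C4) because C6 is sp2, it adds 1,2 to the aldehyde, and mesylation with E1cB elimination gives the E enone before the enol ester meets a free nucleophile at higher temperature.

**Step 6**
Reactants: 11 (1E,3E)-5-oxo-5-[(4aS,8aR)-1,1,6-trimethyl-4a,7,8,8a-tetrahydro-1H-isochromen-4-yl]penta-1,3-dien-1-yl 3-methylbut-2-enoate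
Product: 12 (10R,13S,15S,16R) tricyclic ketone with C4 = CH2 and the C6=C7 enol ether, carrying the (E)-2-(3-methylbut-2-enoyloxy)ethenyl chain on C16
Conditions: Co(salen) (divalent cobalt, 10 mol %), 2,4,6-collidinium tetrafluoroborate (2.5 equiv), nBu4NBF4, MeCN/THF (0.01 M), RVC cathode, Zn anode, undivided cell, 2 mA, 2.5 F/mol, rt
Reagents that add atoms: none
Why: Proposed new method: at the cathode Co(salen) is reduced to monovalent cobalt, which collidinium protonates to a trivalent cobalt hydride that transfers a hydrogen atom to C14 of the trisubstituted alkene (Markovnikov MHAT); the tertiary C13 radical then closes 7-endo-trig onto C16, the β-carbon of the E,E-dienone, through the ground-state conformer in which the CMe2O group is equatorial and the C15–C6 tether axial, so the new bond can only form cis to that tether (C13 set by C15) and the E geometry turns the acyloxyvinyl group outward to the methyl face (C16 set), after which the α-keto radical is reduced and protonated; the closest known reaction types are the iron hydride/silane reductive alkene–enone coupling (MHAT Giese reaction) and cobalt-electrocatalytic HAT hydrofunctionalisation of alkenes, neither shown for a 7-endo closure that builds a bridged bicyclo[4.3.1]decane with a quaternary centre.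

**Step 7**
Reactants: 12 tricyclic ketone (C4 = CH2, C6=C7); 13 2-methoxyallyl bromide
Product: 15 (4S,10R,13S,15S,16S) C4-(2-oxopropyl) tricyclic diketone with the C6=C7 enol ether, via enol ether 14 (not isolated)
Conditions: LiHMDS (1.05 equiv), THF, −78 °C; 13, DMPU, −78 to −30 °C; then 1 M aq. oxalic acid, 0 °C to rt
Reagents that add atoms: water (O)
Why: In this kinetic enolate alkylation with an acetonyl equivalent C4 is the only enolisable position, the electrophile enters anti to the adjacent C16 chain (trans-2,3-disubstituted cycloheptanone, C4 set by C16), one equivalent of base at −78 °C spares the enol ester, and dilute acid hydrolyses only the simple enol ether.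

**Step 8**
Reactants: 15 C4-(2-oxopropyl) tricyclic diketone (C6=C7)
Product: 17 target CNP0237201.2, via hydroperoxide 16 (not isolated)
Conditions: Mn(dpm)3 (trivalent manganese, 10 mol %), PhSiH3, O2 (1 atm), iPrOH/CH2Cl2, 0 °C; then P(OEt)3
Reagents that add atoms: dioxygen (O=O)
Why: In this Mukaiyama-type MHAT reduction–oxygenation of an enone the manganese hydride delivers H to the β-carbon C7, the tertiary α-keto radical at C6 captures O2 on the convex face syn to C15–H because the other face lies under the cyclohexane ring, and phosphite reduces the hydroperoxide, which sets C6 and keeps the pyran cis-fused.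

**Compound list**
1 | (1S,4R)-1-methyl-4-(prop-1-en-2-yl)cyclohex-2-en-1-ol ((1S,4R)-p-mentha-2,8-dien-1-ol; OH cis to isopropenyl) | C[C@@]1(O)C=C[C@H](C(C)=C)CC1 | starting material
2 | but-3-yn-2-one | CC(=O)C#C | starting material
3 | (E)-4-{[(1S,4R)-1-methyl-4-(prop-1-en-2-yl)cyclohex-2-en-1-yl]oxy}but-3-en-2-one | CC(=O)/C=C/O[C@]1(C)C=C[C@H](C(C)=C)CC1 | intermediate
4 | 2-[(1S,6R)-3-methyl-6-(prop-1-en-2-yl)cyclohex-2-en-1-yl]-3-oxobutanal (ring substituents cis; enolised, C-2 of the butanal unfixed) | CC(=O)C(C=O)[C@H]1C=C(C)CC[C@H]1C(C)=C | intermediate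
5 | 1-[(4aS,8aR)-1,1,6-trimethyl-4a,7,8,8a-tetrahydro-1H-isochromen-4-yl]ethan-1-one (cis-fused) | CC(=O)C1=COC(C)(C)[C@@H]2CCC(C)=C[C@H]12 | intermediate
6 | tetrabutylammonium (E)-3-oxoprop-1-en-1-olate (malondialdehyde tetrabutylammonium salt) | [O-]/C=C/C=O.CCCC[N+](CCCC)(CCCC)CCCC | starting material
7 | 3-methylbut-2-enoyl chloride | CC(C)=CC(=O)Cl | starting material
8 | (E)-3-oxoprop-1-en-1-yl 3-methylbut-2-enoate | O=C/C=C/OC(=O)C=C(C)C | intermediate
9 | (E)-3-hydroxy-5-oxo-5-[(4aS,8aR)-1,1,6-trimethyl-4a,7,8,8a-tetrahydro-1H-isochromen-4-yl]pent-1-en-1-yl 3-methylbut-2-enoate (lithium alkoxide in the flask; both carbinol epimers) | CC(C)=CC(=O)O/C=C/C(O)CC(=O)C1=COC(C)(C)[C@@H]2CCC(C)=C[C@H]12 | intermediate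
10 | methanesulfonate of 9 | CC(C)=CC(=O)O/C=C/C(OS(C)(=O)=O)CC(=O)C1=COC(C)(C)[C@@H]2CCC(C)=C[C@H]12 | intermediate
11 | (1E,3E)-5-oxo-5-[(4aS,8aR)-1,1,6-trimethyl-4a,7,8,8a-tetrahydro-1H-isochromen-4-yl]penta-1,3-dien-1-yl 3-methylbut-2-enoate | CC(C)=CC(=O)O/C=C/C=C/C(=O)C1=COC(C)(C)[C@@H]2CCC(C)=C[C@H]12 | intermediate
12 | (10R,13S,15S,16R) tricyclic ketone: C5 ketone, C4 = CH2, C6=C7 enol ether, C10–H and C15–H cis, four-carbon bridge C16–C4–C5–C6 across C13 and C15 on the face of C9, (E)-2-(3-methylbut-2-enoyloxy)ethenyl on C16 syn to the C13 methyl | C1C(=O)C2=COC(C)(C)[C@@H]3CC[C@@](C)(C[C@@H]32)[C@H]1/C=C/OC(=O)C=C(C)C | intermediate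
13 | 3-bromo-2-methoxyprop-1-ene (2-methoxyallyl bromide) | COC(=C)CBr | starting material
14 | C4-(2-methoxyprop-2-enyl) derivative of 12, new group anti to the C16 chain | C=C(OC)C[C@@H]1C(=O)C2=COC(C)(C)[C@@H]3CC[C@@](C)(C[C@@H]32)[C@H]1/C=C/OC(=O)C=C(C)C | intermediate
15 | (4S,10R,13S,15S,16S) C4-(2-oxopropyl) derivative of 12 (the target without the C6 hydroxyl, C6=C7) | CC(=O)C[C@@H]1C(=O)C2=COC(C)(C)[C@@H]3CC[C@@](C)(C[C@@H]32)[C@H]1/C=C/OC(=O)C=C(C)C | intermediate
16 | C6 hydroperoxide corresponding to the target (OOH syn to C15–H) | CC(=O)C[C@@H]1C(=O)[C@]2(OO)COC(C)(C)[C@@H]3CC[C@@](C)(C[C@@H]32)[C@H]1/C=C/OC(=O)C=C(C)C | intermediate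
17 | target, (4S,6R,10R,13S,15S,16S): C6–OH syn to C15–H, C4 acetonyl anti to the C16 (E)-enol ester chain, which is syn to the C13 methyl | CC(=O)C[C@@H]1C(=O)[C@]2(O)COC(C)(C)[C@@H]3CC[C@@](C)(C[C@@H]32)[C@H]1/C=C/OC(=O)C=C(C)C | target

**Step count and risk**
Total steps: 8. Longest linear sequence: 7 steps (1 → 3 → 4 → 5 → 11 → 12 → 15 → 17); step 4 is the side branch.

Three steps most likely to fail:

Step 6 (the proposed new step). Likely failure modes are direct cathodic reduction of the dienone, simple hydrogenation of the C13 radical, and 6-exo attack at C4. The fallback sets out from 11. Dry HBr in CH2Cl2 at −78 °C adds in the Markovnikov sense to the C13=C14 alkene to give the tertiary bromide F1. Bu3SnH/AIBN (slow addition, PhH, 80 °C) then runs the same ring closure as a classical tin hydride radical chain, and the route is rejoined at 12.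

Step 7. The lithium enolate may attack the enol ester, or the electrophile may enter on the wrong face of C4. The fallback sets out from 12. TMSOTf/Et3N (CH2Cl2, 0 °C) gives the trimethylsilyl enol ether F2. SnCl4-promoted Mukaiyama–Michael addition to 2-nitropropene (CH2Cl2, −78 °C) gives the γ-nitro ketone F3. A buffered Nef reaction (TiCl3, NH4OAc, THF/H2O, rt) brings the route back at 15 without any strong base.

Step 8. The manganese hydride may attack the enol ester or senecioate alkenes, or the β-alkoxy enone may be too electron-rich to react. The fallback sets out from 15. RhCl(PPh3)3/Et3SiH (PhH, 50 °C) 1,4-hydrosilylation gives the triethylsilyl enol ether F4. Rubottom oxidation (mCPBA, NaHCO3, CH2Cl2, 0 °C) from the convex face gives the α-silyloxy ketone F5. HF·pyridine (THF, 0 °C) then brings the route back at 17.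

**Further compounds**
F1 | step 6 | (1E,3E)-5-[(4aS,8aR)-6-bromo-1,1,6-trimethyl-4a,5,6,7,8,8a-hexahydro-1H-isochromen-4-yl]-5-oxopenta-1,3-dien-1-yl 3-methylbut-2-enoate (both C–Br epimers) | CC(C)=CC(=O)O/C=C/C=C/C(=O)C1=COC(C)(C)[C@@H]2CCC(C)(Br)C[C@H]12
F2 | step 7 | C5 trimethylsilyl enol ether of 12 (C4=C5) | C1=C(O[Si](C)(C)C)C2=COC(C)(C)[C@@H]3CC[C@@](C)(C[C@@H]32)[C@H]1/C=C/OC(=O)C=C(C)C
F3 | step 7 | C4-(2-nitropropyl) derivative of 12, new group anti to the C16 chain (both nitro epimers) | CC([N+](=O)[O-])C[C@@H]1C(=O)C2=COC(C)(C)[C@@H]3CC[C@@](C)(C[C@@H]32)[C@H]1/C=C/OC(=O)C=C(C)C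
F4 | step 8 | C5 triethylsilyl enol ether of 15 (C5=C6, C7 = CH2) | CC(=O)C[C@@H]1C(O[Si](CC)(CC)CC)=C2COC(C)(C)[C@@H]3CC[C@@](C)(C[C@@H]32)[C@H]1/C=C/OC(=O)C=C(C)C
F5 | step 8 | 6-O-triethylsilyl ether of 17 | CC(=O)C[C@@H]1C(=O)[C@]2(O[Si](CC)(CC)CC)COC(C)(C)[C@@H]3CC[C@@](C)(C[C@@H]32)[C@H]1/C=C/OC(=O)C=C(C)C
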